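A direct plan would start from the intact heterocycle, 1H-pyrrole A1: double hydroxymethylation to the symmetric diol A2, mono-silylation to A3, oxidation and N-phosphanylation to the aldehyde A4, addition of its formyl C–H bond across the terminal alkene A5 with [Rh(coe)2Cl]2, then desilylation.
Its weakest points would be:
(a) the statistical mono-protection of the symmetric, azafulvene-prone diol A2, which could deliver at best about half of the material as A3 and would force recycling on deactivated silica;
(b) the chain-joining hydroacylation of A5 by A4, which would rest on an untested N–P directing group, would compete with decarbonylation and alkene isomerisation, and would be run on the most advanced material;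
(c) the four functional-group steps between A1 and A4, which would form no skeletal bond at all.

Plan of the new route
The retrosynthesis cuts the ring itself: C2–C3 and C4–C5 (a [3+2] cycloaddition) and N1–C5 (an imine condensation); the exocyclic C(=O)–C2 bond is made earlier by C-acylation of an isocyanoacetate.
The enabling feature is that pyrrole C2 lies between N1 and the ketone carbonyl, so N1–C2–C(=O) is an α-amino ketone whose aldimine is a ketone-stabilised azomethine ylide.
C5 with its CH2OH is an aldehyde carbon, and the unsubstituted C3–C4 pair is an acetylene equivalent.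
The only ring therefore forms last, in one flask, from three acyclic components (8, 9, 10) with the whole lipid chain already in place.
Since the two α-substituents come from different components, nothing symmetric has to be desymmetrised, no C–H activation or directing group is needed, and one silyl ether is the only protecting group.

Key step: step 4

Assumption: the transient pyrrolidine 12 forms as a racemic mixture of diastereomers whose configuration is irrelevant, since all four centres vanish on aromatisation; its SMILES is given without stereodescriptors, and the target is achiral.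

Step 1
Reactants: 1 1-bromo-4-methylpentane; 2 12-bromododecanoic acid
Product: 4 16-methylheptadecanoic acid, via (4-methylpentyl)magnesium bromide 3 (not isolated)
Conditions: 1 (2.5 equiv), Mg, THF, 50 °C; then 2, Li2CuCl4 (3 mol%), THF, −20 °C → rt; 1 M HCl work-up
Reagents that add atoms: none
Why: Copper-catalysed Grignard/primary alkyl bromide cross-coupling (Kochi type) on the bromomagnesium carboxylate of 2, which the first equivalent of 3 forms, should join the two sp3 carbons without touching the carboxylate; no stereocentre is formed.

Step 2
Reactants: 4 16-methylheptadecanoic acid; 5 methyl isocyanoacetate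
Product: 7 methyl 5-(15-methylhexadecyl)-1,3-oxazole-4-carboxylate, via 16-methylheptadecanoyl chloride 6 (not isolated)
Conditions: (COCl)2 (1.3 equiv), DMF (cat.), CH2Cl2, 0 °C → rt, evaporate; then 5 (1.1 equiv), Et3N (3 equiv), DMAP (10 mol%), THF, 0 °C → 50 °C
Reagents that add atoms: none
Why: Schöllkopf oxazole synthesis, in which the isocyanoacetate anion is C-acylated by the acid chloride and the enolate oxygen closes onto the isocyanide carbon, should form the future C(=O)–C2 bond and deliver the α-amino ketone in a masked form that cannot self-condense.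

Step 3
Reactants: 7 methyl 5-(15-methylhexadecyl)-1,3-oxazole-4-carboxylate
Product: 8 1-amino-17-methyloctadecan-2-one hydrochloride
Conditions: 6 M aq. HCl–1,4-dioxane (1:1), 100 °C; cool, filter, wash with Et2O
Reagents that add atoms: hydrogen chloride, Cl
Why: Acid hydrolysis of the oxazole (C2 lost as formic acid), ester hydrolysis and decarboxylation of the β-keto acid should give the α-amino ketone, isolated as its hydrochloride because the free base would dimerise to a dihydropyrazine.

Step 4
Reactants: 8 1-amino-17-methyloctadecan-2-one hydrochloride; 9 2-{[tert-butyl(dimethyl)silyl]oxy}acetaldehyde; 10 (E)-1,2-bis(benzenesulfonyl)ethene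
Product: 13 1-[5-({[tert-butyl(dimethyl)silyl]oxy}methyl)-1H-pyrrol-2-yl]-16-methylheptadecan-1-one, via silyloxy aldimine 11 (not isolated), via bis-sulfonyl pyrrolidine 12 (not isolated)
Conditions: 9 (1.05 equiv), Et3N (1.05 equiv, dropwise), MgSO4, THF, 0 °C → rt; filtration under Ar; then 10 (1.05 equiv), AgOAc (10 mol%), PPh3 (10 mol%), Et3N (10 mol%), rt, dark; then DBU (3 equiv), rt
Reagents that add atoms: none
Why: Proposed new method: the free amine of 8 condenses with 9 to the aldimine 11, whose CH2 between the imine nitrogen and the ketone is deprotonated inside an N,O-chelate of monovalent silver to a ketone-stabilised N-metalated azomethine ylide; this adds to the symmetric, doubly activated alkene 10, and DBU then removes two benzenesulfinates from 12 (first by E1cB from the ketone α-carbon C2, then by nitrogen-assisted loss from C4 and tautomerisation of the 2H-pyrrole) to give the aromatic 13. The closest known reaction type is the silver- or copper-catalysed cycloaddition of aryl aldimines of glycine esters with 1,2-bis(benzenesulfonyl)ethene as an acetylene equivalent, followed by base-induced aromatisation to 5-arylpyrrole-2-carboxylates; new here are the ketone as the ylide-stabilising group and an enolisable α-silyloxy aldehyde as the imine partner. The pyrrolidine ring is closed by an intermolecular [3+2] cycloaddition (concerted or Michael–Mannich) that forms C2–C3 and C4–C5 onto the N1–C5 bond made by the condensation. No stereocentre has to be controlled, since the four transient centres of 12 are all erased on aromatisation. The selectivity needed is regiochemical and is fixed by construction: the two ylide carbons become the acyl-bearing C2 and the silyloxymethyl-bearing C5, 10 is symmetric, and the amine is converted fully into 11 before 10 is added, so aza-Michael addition cannot compete. The ketone is a better acidifying and chelating group than an ester, so ylide formation should be easier than in the precedent, and either prototropic form of the imine leads to the same dipole.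

Step 5
Reactants: 13 1-[5-({[tert-butyl(dimethyl)silyl]oxy}methyl)-1H-pyrrol-2-yl]-16-methylheptadecan-1-one
Product: 14 1-[5-(hydroxymethyl)-1H-pyrrol-2-yl]-16-methylheptadecan-1-one
Conditions: n-Bu4NF (1.1 equiv), THF, 0 °C; pH 7 buffer work-up
Reagents that add atoms: none
Why: Fluoride-mediated cleavage of the primary silyl ether, driven by Si–F bond formation, should free the carbinol under non-acidic conditions, which matters because pyrrol-2-ylmethanols ionise to azafulvenium ions in acid even when tempered by a 2-acyl group.

Compound list
1 | 1-bromo-4-methylpentane | CC(C)CCCBr | starting material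
2 | 12-bromododecanoic acid | OC(=O)CCCCCCCCCCCBr | starting material
3 | (4-methylpentyl)magnesium bromide | CC(C)CCC[Mg]Br | intermediate
4 | 16-methylheptadecanoic acid | CC(C)CCCCCCCCCCCCCCC(=O)O | intermediate
5 | methyl isocyanoacetate | [C-]#[N+]CC(=O)OC | starting material
6 | 16-methylheptadecanoyl chloride | CC(C)CCCCCCCCCCCCCCC(=O)Cl | intermediate
7 | methyl 5-(15-methylhexadecyl)-1,3-oxazole-4-carboxylate | COC(=O)c1ncoc1CCCCCCCCCCCCCCC(C)C | intermediate
8 | 1-amino-17-methyloctadecan-2-one hydrochloride | CC(C)CCCCCCCCCCCCCCC(=O)CN.Cl | intermediate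
9 | 2-{[tert-butyl(dimethyl)silyl]oxy}acetaldehyde | O=CCO[Si](C)(C)C(C)(C)C | starting material
10 | (E)-1,2-bis(benzenesulfonyl)ethene | O=S(=O)(/C=C/S(=O)(=O)c1ccccc1)c1ccccc1 | starting material
11 | 1-[(E)-(2-{[tert-butyl(dimethyl)silyl]oxy}ethylidene)amino]-17-methyloctadecan-2-one | CC(C)CCCCCCCCCCCCCCC(=O)C/N=C/CO[Si](C)(C)C(C)(C)C | intermediate
12 | 1-[3,4-bis(benzenesulfonyl)-5-({[tert-butyl(dimethyl)silyl]oxy}methyl)pyrrolidin-2-yl]-16-methylheptadecan-1-one (racemic, mixture of diastereomers) | CC(C)CCCCCCCCCCCCCCC(=O)C1NC(CO[Si](C)(C)C(C)(C)C)C(S(=O)(=O)c2ccccc2)C1S(=O)(=O)c3ccccc3 | intermediate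
13 | 1-[5-({[tert-butyl(dimethyl)silyl]oxy}methyl)-1H-pyrrol-2-yl]-16-methylheptadecan-1-one | CC(C)CCCCCCCCCCCCCCC(=O)c1ccc(CO[Si](C)(C)C(C)(C)C)[nH]1 | intermediate
14 | 1-[5-(hydroxymethyl)-1H-pyrrol-2-yl]-16-methylheptadecan-1-one (achiral) | CC(C)CCCCCCCCCCCCCCC(=O)c1ccc(CO)[nH]1 | target

Total step count: 5. Longest linear sequence: 5 steps (1 and 2 → 4 → 7 → 8 → 13 → 14).

Steps most likely to fail

1. Step 4 (Proposed new method). Three processes could go wrong. The liberated amino ketone could self-condense before the imine has formed. The enolisable imine could undergo aldol-type self-condensation. A stepwise Michael addition could lose one sulfinate before ring closure, which would stall the sequence short of aromatisation. The fallback uses known chemistry, a Hemetsberger–Knittel-type pyrrole synthesis from a dienyl azide; it sets out from 8 and returns at 13. Diazo transfer to 8 (imidazole-1-sulfonyl azide hydrogen sulfate, CuSO4 cat., NaHCO3, MeOH) would give 1-azido-17-methyloctadecan-2-one F1. DBU-catalysed aldol addition of F1 to the known aldehyde (2E)-4-{[tert-butyl(dimethyl)silyl]oxy}but-2-enal F2 (THF, −20 °C) would give (2E)-5-azido-1-{[tert-butyl(dimethyl)silyl]oxy}-4-hydroxy-21-methyldocos-2-en-6-one F3. Mesylation (MsCl, Et3N, CH2Cl2, 0 °C) would give (2E)-5-azido-1-{[tert-butyl(dimethyl)silyl]oxy}-21-methyl-6-oxodocos-2-en-4-yl methanesulfonate F4, which would eliminate in the same flask to the dienyl azide (2E)-5-azido-1-{[tert-butyl(dimethyl)silyl]oxy}-21-methyldocosa-2,4-dien-6-one F5. Loss of N2 from F5, in toluene at 100 °C or with Rh2(O2CC3F7)4 at rt, should pass through the 2-vinyl-2H-azirine and the 2H-pyrrole to 13, with the same unambiguous 2,5-pattern.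

2. Step 5. Basic fluoride could deprotonate the acidic pyrrole N–H and trigger base-induced oligomerisation of the pyrrolylmethanol, or the cleavage could stay incomplete. The fallback sets out from 12 and returns at 14. Step 4 would be stopped before the DBU addition and 12 isolated. The silyl ether would be cleaved at this non-aromatic stage, where no azafulvene can form, with HF·pyridine in THF at 0 °C, to give 1-[3,4-bis(benzenesulfonyl)-5-(hydroxymethyl)pyrrolidin-2-yl]-16-methylheptadecan-1-one F6. DBU (3 equiv, THF, rt) would then aromatise F6 directly to 14, so the pyrrole carbinol would never meet fluoride.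

3. Step 3. Poor solubility of the lipophilic oxazole in aqueous acid could leave ring hydrolysis or decarboxylation incomplete. The fallback sets out from 4 and returns at 8. Activation of 4 with 1,1'-carbonyldiimidazole (THF, rt) would give 1-(1H-imidazol-1-yl)-16-methylheptadecan-1-one F7. C-acylation of the nitromethane anion (CH3NO2, KOtBu, DMSO, rt) would give 17-methyl-1-nitrooctadecan-2-one F8. Hydrogenation of F8 (H2, Pd/C, methanolic HCl) would give 8.

Further compounds
F1 | step 4 | 1-azido-17-methyloctadecan-2-one | CC(C)CCCCCCCCCCCCCCC(=O)CN=[N+]=[N-]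
F2 | step 4 | (2E)-4-{[tert-butyl(dimethyl)silyl]oxy}but-2-enal | O=C/C=C/CO[Si](C)(C)C(C)(C)C
F3 | step 4 | (2E)-5-azido-1-{[tert-butyl(dimethyl)silyl]oxy}-4-hydroxy-21-methyldocos-2-en-6-one (mixture of diastereomers) | CC(C)CCCCCCCCCCCCCCC(=O)C(N=[N+]=[N-])C(O)/C=C/CO[Si](C)(C)C(C)(C)C
F4 | step 4 | (2E)-5-azido-1-{[tert-butyl(dimethyl)silyl]oxy}-21-methyl-6-oxodocos-2-en-4-yl methanesulfonate (mixture of diastereomers) | CC(C)CCCCCCCCCCCCCCC(=O)C(N=[N+]=[N-])C(OS(C)(=O)=O)/C=C/CO[Si](C)(C)C(C)(C)C
F5 | step 4 | (2E)-5-azido-1-{[tert-butyl(dimethyl)silyl]oxy}-21-methyldocosa-2,4-dien-6-one (4,5-geometry not defined) | CC(C)CCCCCCCCCCCCCCC(=O)C(N=[N+]=[N-])=C/C=C/CO[Si](C)(C)C(C)(C)C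
F6 | step 5 | 1-[3,4-bis(benzenesulfonyl)-5-(hydroxymethyl)pyrrolidin-2-yl]-16-methylheptadecan-1-one (racemic, mixture of diastereomers) | CC(C)CCCCCCCCCCCCCCC(=O)C1NC(CO)C(S(=O)(=O)c2ccccc2)C1S(=O)(=O)c3ccccc3
F7 | step 3 | 1-(1H-imidazol-1-yl)-16-methylheptadecan-1-one | CC(C)CCCCCCCCCCCCCCC(=O)n1ccnc1
F8 | step 3 | 17-methyl-1-nitrooctadecan-2-one | CC(C)CCCCCCCCCCCCCCC(=O)C[N+](=O)[O-]
A1 | direct plan | 1H-pyrrole | c1cc[nH]c1
A2 | direct plan | (1H-pyrrole-2,5-diyl)dimethanol | OCc1ccc(CO)[nH]1
A3 | direct plan | [5-({[tri(propan-2-yl)silyl]oxy}methyl)-1H-pyrrol-2-yl]methanol | OCc1ccc(CO[Si](C(C)C)(C(C)C)C(C)C)[nH]1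
A4 | direct plan | 1-(diphenylphosphanyl)-5-({[tri(propan-2-yl)silyl]oxy}methyl)-1H-pyrrole-2-carbaldehyde | O=Cc1ccc(CO[Si](C(C)C)(C(C)C)C(C)C)n1P(c2ccccc2)c3ccccc3
A5 | direct plan | 15-methylhexadec-1-ene | C=CCCCCCCCCCCCCC(C)C
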